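## Structural features

The target is a 2,3-dihydro-1-benzofuran: a benzene ring fused through C3a–C7a to a five-membered ether ring (O1, C2, C3), with an acetyl group on C5 and a methoxy group on C6. C2 carries an isopropenyl group and C3 an acyloxy group; these adjacent stereocentres are 2R and 3S, and the two substituents are trans. The acyl group is (2Z)-2-(acetoxymethyl)but-2-enoyl: the β-methyl group is cis to the carboxyl carbon, the less stable arrangement of a trisubstituted acrylate, and the acetoxymethyl group makes the alkene an SN2′ acceptor. C3 is benzylic, para to the methoxy group and ortho to the ring oxygen, so any C3–O bond ionises easily, and loss of the C3 oxygen together with the C2 hydrogen would give an aromatic benzofuran. The methyl ketone is enolisable and is a second carbonyl chromophore. The real difficulty is the trans O/isopropenyl pair in one absolute configuration on a ring that tends to aromatise, with no other stereocentre to lean on, followed by attachment of an acid that isomerises on acyl activation. The key step uses the chain O(on C3)–C3–C2–C(CH3)(=CH2): tying that oxygen to the future isopropenyl carbon gives a 2,2-dimethyloxetane fused across C2–C3, which is the [2+2] adduct of an aldehyde carbonyl (C3=O) and an enol ether double bond (C2=C(CH3)2) held together by O1 and the benzene ring.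

## Logic of the disconnections

17 ⇒ 9 + 16. The bond cut is C3–O of the ester, not the acyl C–O bond. Cutting there lets the acid enter as a carboxylate nucleophile, so its Z alkene is never exposed to acyl activation, and the substitution at C3 corrects the configuration at the same time. The gain is that the whole side chain is removed and the stereochemical problem is reduced to a small bicyclic alcohol with the C3 configuration opposite to the target. The demand is a clean inversion at a benzylic carbon that ionises easily, without elimination toward the aromatic furan.

9 ⇒ 8. No bond is cut; one enantiomer is taken from the racemate. Nothing earlier in the route can set the absolute configuration by established means, so it is sorted here, at the first compound with a handle (a secondary hydroxyl). The demand is that an acyl-transfer enzyme distinguishes the two enantiomers of a hindered benzylic carbinol.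

8 ⇒ 7. The hydroxyl oxygen on C3 and the isopropenyl carbon are reconnected as an O–C(CH3)2 bond (a methyl C–H and the O–H are paired up). This turns two independent stereocentres into a fused four/five ring pair, in which only the cis arrangement can exist. The demand on the forward step is a β-elimination that removes a methyl hydrogen and breaks only the O–C(CH3)2 bond, under conditions that do not ionise C3–O.

7 ⇒ 6. The bonds cut are C2–C3 and O–C(CH3)2, a [2+2] cycloreversion. Both rings other than the benzene ring and both stereocentres disappear, leaving a flat, achiral benzaldehyde with an enol ether on the ortho oxygen. The demand is a photochemical step that is intramolecular, selective for the aldehyde over the acetyl carbonyl, and regioselective for the fused adduct.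

6 ⇒ 5. No skeletal bond is cut; the double bond is moved out of conjugation with oxygen. The enol ether cannot be made by direct alkylation of a phenol, while the allylic ether can. The demand is an isomerisation catalyst that tolerates an aldehyde and a ketone and works on a 1,1-disubstituted alkene.

5 ⇒ 3 + 4, and 3 ⇒ 1 (through 2). The O–CH2 bond and then the aryl–CHO bond are cut. Both are standard phenol chemistry, and the ortho-formylation must go to the position para to the methoxy group rather than between the two oxygens.

16 ⇒ 15 ⇒ 13 ⇒ 12 ⇒ 10 (through 14 and 11). The O-acetyl bond, then the C2–CO2H bond, are cut, and the alkene geometry is traced back to an α-bromo enal. The reason is geometric: in 12 the stable isomer has the methyl group cis to bromine and trans to the formyl carbon. If the formyl carbon becomes the CH2O group and the bromine is replaced by the carboxyl group with retention, the methyl group ends cis to the carboxyl group, which is the otherwise disfavoured Z acid. The demand is a vinyl anion that keeps its geometry until it is carboxylated.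

## Other disconnections considered

Alternative 1: The cut is O1–C2, with O1 reconnected to the carbon that becomes the isopropenyl group, so the dihydrofuran is traced back to a 2,2-dimethylchroman. Forward, the chromene A1 (one annulation step from 1) would be epoxidised enantioselectively, the epoxide opened at C4 with inversion, and the C4 hydroxyl silylated to give the trans alcohol A2. Triflation of the C3 hydroxyl of A2 then lets the ring oxygen move from C(CH3)2 to C3 with inversion; the tertiary cation loses a methyl proton and the silyl ether A3 results.
- In favour: both stereocentres come from one catalytic asymmetric epoxidation of a 2,2-dimethylchromene, a substrate class on which Mn(salen)Cl-type catalysts are at their best. On absolute stereocontrol and material throughput this is better than the chosen plan, which resolves a racemate and gives up half the material. The trans relation follows directly, so no later inversion is needed.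
- Against: the migrating oxygen is an aryl ether oxygen para to the acetyl group, a weak neighbouring group. The C4–C4a bond is as well aligned with an equatorial C3 triflate as the O1–C(CH3)2 bond, and a 1,2-aryl shift, helped by the C4 oxygen and the para-methoxy group, would contract the ring in the wrong sense. The cation may also lose the ring proton or be captured, and the two secondary hydroxyls must first be differentiated. Desilylation and acylation with activated 16 follow, and acyl activation is where the Z alkene of 16 is at risk.
- Comparison: both plans use a temporary ring that is opened to release the isopropenyl group. Alternative 1 is a ground-state cationic rearrangement whose outcome depends on which of two aligned bonds migrates; the chosen plan is a photochemical closure whose regiochemistry is fixed by the tether. The longest linear sequences are equal at seven steps.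

Alternative 2: The cuts are C2–C3 and O1–C2, a [4+1] disconnection to the salicylaldehyde 3 and a one-carbon donor carrying the isopropenyl group, the sulfonium salt A4 (drawn with one enantiomer of a C2-symmetric thiolane; the sense of induction would have to be established). Forward, the ylide from A4 adds to the aldehyde carbon and the neighbouring phenoxide displaces the sulfide from the allylic carbon, directly (5-exo) or through the vinyl epoxide, to give the trans alcohol A5.
- In favour: it is the shortest entry, two steps from 1 to the bicyclic alcohol against six to 9. It is polarity-matched ground-state chemistry, the trans isomer needed is the expected one, and the chiral sulfide can be recovered. On step count and directness of the trans relation it is clearly better than the chosen plan.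
- Against: the phenol must be deprotonated for the ylide to survive, and the resulting phenoxide makes the ortho aldehyde a poor electrophile. The acetyl group offers an enolisable methyl and a second carbonyl to a basic ylide. Allyl sulfonium ylides can rearrange by [2,3] shift, and their additions to aldehydes are less diastereo- and enantioselective than those of benzyl ylides. If the epoxide forms first, ring closure needs an endo opening. A5 must then be acylated with activated 16, with the isomerisation risk that the chosen plan avoids.
- Comparison: Alternative 2 sets both centres by reagent control in one ionic step. The chosen plan sets the relative configuration by ring strain, which is more certain, and the absolute one by resolution, which is less economical. On stereochemical certainty the chosen plan is ahead; on length Alternative 2 is ahead.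

Alternative 3: The cuts are C3a–C3 and O1–C2, leading to the iodophenol A6 (one iodination from 1) and the dienyl acetate A7. Forward, the arylpalladium species formed from A6 and zerovalent palladium adds to the acetoxy-bearing diene terminus, and the phenoxide closes onto the internal carbon of the π-allyl palladium intermediate, giving the acetate A8.
- In favour: ring, both stereocentres, the isopropenyl group and the C3 oxygen arrive in one catalytic step from two simple pieces. Asymmetric diene heteroannulations of halophenols to 2-alkenyl dihydrobenzofurans are established, so absolute control by a chiral ligand is conceivable. In convergence and catalytic enantiocontrol this is equal or superior to the chosen plan.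
- Against: the aryl group must add to the more hindered, oxygen-bearing terminus, against the usual preference for the free CH2 terminus; the usual mode would place the ring oxygen on the methyl-bearing carbon and give the wrong constitution. β-Acetoxy elimination can follow insertion. Syn/anti equilibration of the π-allyl intermediate and reversible ionisation of the allylic aryl ether can erode both relative and absolute configuration. The acetate on C3 must still be exchanged for the acyl group of 16, which adds two steps and acyl activation of 16.
- Comparison: Alternative 3 is the shortest on paper (about four linear steps), but its regiochemistry rests on an insertion running against its normal bias. The chosen plan is longer, but the tether leaves only one way for the two bonds to form.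

Key step: step 4

Remarks on the chemistry assumed:
- 1, 4 and 10 are taken as purchased.
- Locants C2, C3, O1, C3a and C7a are those of the 2,3-dihydro-1-benzofuran of the target throughout.
- The photocycloaddition is run without a chiral controller. 7 and 8 are therefore racemates, drawn and named as the enantiomer that leads to the target; the single enantiomer is secured in step 6.
- The structures were checked against the target: 7 has the target's arrangement at C2 and the opposite one at C3, and the acid needed is the 2Z isomer (methyl cis to carboxyl).

## Route

Step 1
Reactants: 1 1-(4-hydroxy-2-methoxyphenyl)ethanone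
Product: 3 5-acetyl-2-hydroxy-4-methoxybenzaldehyde, via hydroxymethyl phenol 2 (not isolated)
Conditions: MgCl2, Et3N, (CH2O)n, MeCN, reflux; then 1 M HCl
Reagents that add atoms: paraformaldehyde (as formaldehyde), C=O
Why: Casnati–Skattebøl ortho-formylation: the magnesium phenoxide delivers formaldehyde to the ortho carbon through a chelate, and the hydroxymethyl intermediate is oxidised by a second formaldehyde through hydride transfer. Of the two ortho positions, the one para to the methoxy group is open, while the other lies between two oxygen substituents.

Step 2
Reactants: 3 5-acetyl-2-hydroxy-4-methoxybenzaldehyde; 4 3-chloro-2-methylprop-1-ene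
Product: 5 5-acetyl-4-methoxy-2-[(2-methylprop-2-en-1-yl)oxy]benzaldehyde
Conditions: K2CO3, DMF, 60 °C
Reagents that add atoms: none
Why: Williamson etherification of the phenoxide with an allylic chloride (SN2). Carbonate in DMF is too weak a base to start a Claisen–Schmidt condensation between the acetyl and formyl groups.

Step 3
Reactants: 5 5-acetyl-4-methoxy-2-[(2-methylprop-2-en-1-yl)oxy]benzaldehyde
Product: 6 5-acetyl-4-methoxy-2-[(2-methylprop-1-en-1-yl)oxy]benzaldehyde
Conditions: RuHCl(CO)(PPh3)3 (5 mol %), toluene, 90 °C
Reagents that add atoms: none
Why: Ruthenium hydride-catalysed isomerisation of an allyl ether to the enol ether by hydrometalation and β-hydride elimination. The trisubstituted, oxygen-conjugated alkene is the thermodynamic product and has no E/Z isomers because its β-carbon carries two methyl groups.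

Step 4
Reactants: 6 5-acetyl-4-methoxy-2-[(2-methylprop-1-en-1-yl)oxy]benzaldehyde
Product: 7 rac-1-[(2aS,7bR)-5-methoxy-2,2-dimethyl-2a,7b-dihydro-2H-oxeto[3,2-b][1]benzofuran-6-yl]ethanone (cis-fused oxetane; oxetane O on C3 and C(CH3)2 on C2 of the dihydrobenzofuran)
Conditions: hν (365 nm), degassed C6H6, 3 mM, 20 °C
Reagents that add atoms: none
Why: Excitation of the aryl aldehyde and intersystem crossing give a triplet whose oxygen attacks the electron-rich β-carbon of the tethered enol ether (the future isopropenyl carbon), forming the O–C(CH3)2 bond and a 1,4-biradical made of a benzylic ketyl centre and an α-aryloxy centre; after spin inversion these combine to form the C2–C3 bond. The closest known reaction type is the Paternò–Büchi addition of aromatic aldehydes to enol ethers, which gives 3-alkoxyoxetanes with this orientation, together with intramolecular variants in which a short tether closes a second ring. The oxetane closes stepwise, O–C bond first and C–C bond by radical recombination; the dihydrofuran ring closes in that same recombination as a five-membered closure between C3 and C2 across the C3a–C7a–O1 tether. Both new stereocentres (C2 and C3, positions 2a and 7b of 7) are fixed relative to each other by ring strain, since an oxetane fused to a five-membered ring can only be cis; nothing controls the absolute sense, so 7 is expected as the racemate. The step needs selectivity for the aldehyde over the acetyl carbonyl, which the substrate provides because only the aldehyde has an alkene within reach and the acetyl group's only intramolecular outlet, δ-hydrogen abstraction from the methoxy group, is slow. It needs the fused rather than the bridged adduct, which the polarisation of the enol ether and the strain of the bridged alternative favour, and it needs intramolecular addition to outrun intermolecular addition, which high dilution provides. The only δ-hydrogen of the aldehyde is vinylic, so hydrogen abstraction should not compete, and the gem-dimethyl terminus leaves no alkene geometry to control.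

Step 5
Reactants: 7 rac-1-[(2aS,7bR)-5-methoxy-2,2-dimethyl-2a,7b-dihydro-2H-oxeto[3,2-b][1]benzofuran-6-yl]ethanone
Product: 8 rac-1-[(2R,3R)-3-hydroxy-6-methoxy-2-(prop-1-en-2-yl)-2,3-dihydro-1-benzofuran-5-yl]ethanone (cis alcohol)
Conditions: Et2Al(TMP) (4 equiv; from 2,2,6,6-tetramethylpiperidine, n-BuLi and Et2AlCl), toluene, 0 °C, slow addition of 7 to the reagent; then aq. KNaC4H4O6 (potassium sodium tartrate)
Reagents that add atoms: none
Why: Aluminium amide-promoted syn β-elimination, the oxetane counterpart of the epoxide-to-allylic-alcohol isomerisation: aluminium binds the oxetane oxygen and the amide nitrogen removes a methyl hydrogen through a six-membered transition state, breaking only the O–C(CH3)2 bond, so C3–O and both stereocentres are untouched and the cis alcohol results. A base is chosen over a Lewis acid because ionisation would occur at benzylic C3 and end in the aromatic benzofuran. The acetyl group is held as its aluminium enolate by the excess reagent and returns on work-up.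

Step 6
Reactants: 8 rac-1-[(2R,3R)-3-hydroxy-6-methoxy-2-(prop-1-en-2-yl)-2,3-dihydro-1-benzofuran-5-yl]ethanone
Product: 9 1-[(2R,3R)-3-hydroxy-6-methoxy-2-(prop-1-en-2-yl)-2,3-dihydro-1-benzofuran-5-yl]ethanone (single enantiomer)
Conditions: immobilised Candida antarctica lipase B, vinyl acetate, t-BuOMe, 35 °C, run to just past half conversion; chromatography
Reagents that add atoms: none
Why: Lipase-catalysed kinetic resolution of a secondary benzylic alcohol by irreversible acyl transfer. By analogy with indan-1-ol-type carbinols (aryl flank as the large group) the (2S,3S) enantiomer is expected to be acetylated and the (2R,3R) alcohol to remain, and the slow enantiomer can be brought to high purity by running past half conversion. No stereocentre is touched; the assignment must be confirmed before step 11.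

Step 7
Reactants: 10 (2E)-but-2-enal
Product: 12 (2Z)-2-bromobut-2-enal, via 2,3-dibromobutanal 11 (not isolated)
Conditions: Br2, CH2Cl2, 0 °C; then Et3N, 0 °C → rt
Reagents that add atoms: bromine, BrBr
Why: Anti addition of bromine to the alkene, then base-induced dehydrobromination (loss of the acidic C2 hydrogen and the C3 bromide, E1cB-like), should give the α-bromo enal as the thermodynamically favoured Z isomer, with the methyl group trans to the formyl group and cis to bromine.

Step 8
Reactants: 12 (2Z)-2-bromobut-2-enal
Product: 13 (2Z)-2-bromobut-2-en-1-ol
Conditions: NaBH4, CeCl3·7H2O, MeOH, 0 °C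
Reagents that add atoms: none
Why: Luche reduction: cerium-assisted borohydride reduces the aldehyde 1,2 and leaves the vinyl bromide and the alkene geometry untouched, so CH2OH ends trans to the methyl group.

Step 9
Reactants: 13 (2Z)-2-bromobut-2-en-1-ol
Product: 15 (2Z)-2-(hydroxymethyl)but-2-enoic acid, via dilithio alkoxide 14 (not isolated)
Conditions: t-BuLi (3.1 equiv), Et2O, −78 °C; CO2, −78 → 0 °C; then 1 M HCl
Reagents that add atoms: carbon dioxide, O=C=O
Why: Deprotonation of the hydroxyl, then bromine–lithium exchange, gives a vinyllithium that keeps its geometry at −78 °C and is carboxylated with retention, so the carboxyl group takes the place of bromine, cis to the methyl group. The third equivalent of t-BuLi consumes the alkyl bromide formed in the exchange.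

Step 10
Reactants: 15 (2Z)-2-(hydroxymethyl)but-2-enoic acid
Product: 16 (2Z)-2-[(acetyloxy)methyl]but-2-enoic acid
Conditions: Ac2O, pyridine, 0 °C → rt; then H2O
Reagents that add atoms: acetic anhydride, CC(=O)OC(C)=O
Why: O-Acetylation of the primary allylic alcohol; any mixed anhydride at the carboxyl group is hydrolysed in the aqueous work-up. Pyridine is used without a stronger nucleophilic catalyst to avoid conjugate addition that could isomerise the Z alkene.

Step 11
Reactants: 9 1-[(2R,3R)-3-hydroxy-6-methoxy-2-(prop-1-en-2-yl)-2,3-dihydro-1-benzofuran-5-yl]ethanone; 16 (2Z)-2-[(acetyloxy)methyl]but-2-enoic acid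
Product: 17 (2R,3S)-5-acetyl-6-methoxy-2-(prop-1-en-2-yl)-2,3-dihydro-1-benzofuran-3-yl (2Z)-2-[(acetyloxy)methyl]but-2-enoate
Conditions: PPh3, DIAD, toluene, 0 °C (betaine pre-formed); then 16, then 9, 0 °C → rt
Reagents that add atoms: none
Why: Mitsunobu esterification: the alkoxyphosphonium ion of 9 is displaced by the carboxylate of 16 with inversion at C3 (R to S), the nucleophile entering on the face opposite both the leaving group and the C2 isopropenyl group, which gives the trans ester. The acid reacts as a carboxylate and is never activated at its acyl carbon, which protects its Z alkene, and pre-forming the betaine leaves no free phosphine to add to the acetoxymethyl acrylate.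

## Compound list

1 | 1-(4-hydroxy-2-methoxyphenyl)ethanone | CC(=O)c1ccc(O)cc1OC | starting material
2 | 1-[4-hydroxy-5-(hydroxymethyl)-2-methoxyphenyl]ethanone (present as its magnesium phenoxide) | CC(=O)c1cc(CO)c(O)cc1OC | intermediate (not isolated)
3 | 5-acetyl-2-hydroxy-4-methoxybenzaldehyde | CC(=O)c1cc(C=O)c(O)cc1OC | intermediate
4 | 3-chloro-2-methylprop-1-ene | C=C(C)CCl | starting material
5 | 5-acetyl-4-methoxy-2-[(2-methylprop-2-en-1-yl)oxy]benzaldehyde | CC(=O)c1cc(C=O)c(OCC(C)=C)cc1OC | intermediate
6 | 5-acetyl-4-methoxy-2-[(2-methylprop-1-en-1-yl)oxy]benzaldehyde | CC(=O)c1cc(C=O)c(OC=C(C)C)cc1OC | intermediate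
7 | rac-1-[(2aS,7bR)-5-methoxy-2,2-dimethyl-2a,7b-dihydro-2H-oxeto[3,2-b][1]benzofuran-6-yl]ethanone (racemate; enantiomer shown leads to the target) | CC(=O)c1cc2c(cc1OC)O[C@H]3[C@@H]2OC3(C)C | intermediate
8 | rac-1-[(2R,3R)-3-hydroxy-6-methoxy-2-(prop-1-en-2-yl)-2,3-dihydro-1-benzofuran-5-yl]ethanone (racemic cis alcohol) | C=C(C)[C@H]1Oc2cc(OC)c(C(C)=O)cc2[C@H]1O | intermediate
9 | 1-[(2R,3R)-3-hydroxy-6-methoxy-2-(prop-1-en-2-yl)-2,3-dihydro-1-benzofuran-5-yl]ethanone (single enantiomer) | C=C(C)[C@H]1Oc2cc(OC)c(C(C)=O)cc2[C@H]1O | intermediate
10 | (2E)-but-2-enal | C/C=C/C=O | starting material
11 | (2R*,3S*)-2,3-dibromobutanal (racemic anti adduct; (2S,3R) enantiomer shown) | C[C@@H](Br)[C@@H](Br)C=O | intermediate (not isolated)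
12 | (2Z)-2-bromobut-2-enal | C/C=C(\Br)C=O | intermediate
13 | (2Z)-2-bromobut-2-en-1-ol | C/C=C(\Br)CO | intermediate
14 | lithium (2E)-2-lithiobut-2-en-1-olate (geometry of 13 retained; descriptor changes because lithium ranks below carbon) | C/C=C(\[Li])CO[Li] | intermediate (not isolated)
15 | (2Z)-2-(hydroxymethyl)but-2-enoic acid | C/C=C(\C(=O)O)CO | intermediate
16 | (2Z)-2-[(acetyloxy)methyl]but-2-enoic acid | C/C=C(\C(=O)O)COC(C)=O | intermediate
17 | (2R,3S)-5-acetyl-6-methoxy-2-(prop-1-en-2-yl)-2,3-dihydro-1-benzofuran-3-yl (2Z)-2-[(acetyloxy)methyl]but-2-enoate | C=C(C)[C@H]1Oc2cc(OC)c(C(C)=O)cc2[C@@H]1OC(=O)/C(=C\C)COC(C)=O | target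

## Step count and least certain steps

Total step count: 11 (seven in the main line, four for the side-chain acid). Longest linear sequence: 7 steps (steps 1–6 and 11).

Step 4 (key step).
- What may go wrong: the aldehyde sits between two alkoxy donors, so its lowest triplet may have too little n,π* character and decay without bonding. Electron transfer from the enol ether may lead to fragmentation. Intermolecular addition through the acetyl carbonyl may produce oligomers if dilution is insufficient.
- Fallback: set out from 5 and irradiate it under the same conditions. The excited aldehyde should then abstract a hydrogen from the O–CH2 group (Norrish–Yang cyclisation of an ortho-alkoxy aryl aldehyde), and the 1,5-biradical closes the same C2–C3 bond. This would give the racemic cis alcohol 8 together with its trans epimer, rac-1-[(2R,3S)-3-hydroxy-6-methoxy-2-(prop-1-en-2-yl)-2,3-dihydro-1-benzofuran-5-yl]ethanone F1 (the racemate of A5). After separation the route is rejoined at 8, and steps 3–5 are bypassed.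

Step 3.
- What may go wrong: slow isomerisation of a 1,1-disubstituted allyl ether, and side reactions of the ruthenium hydride with the aldehyde (reduction or decarbonylation) on prolonged heating.
- Fallback: set out from 3 and form the enol ether directly by Chan–Lam coupling of the phenol with 2-methylprop-1-enylboronic acid (Cu(OAc)2, pyridine, 4 Å sieves, CH2Cl2, air, rt), coming back at 6. This makes no new compound (F0) and replaces steps 2 and 3.

Step 5.
- What may go wrong: incomplete enolisation of the acetyl group followed by aldol self-condensation. Removal of the C2 hydrogen, or metalation of the ring between the two oxygens, would open the oxetane toward the aromatic benzofuran.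
- Fallback: set out from 7 and mask the ketone under basic conditions (LiN(SiMe3)2, t-BuMe2SiCl, THF, −78 °C) as the silyl enol ether, rac-tert-butyl({1-[(2aS,7bR)-5-methoxy-2,2-dimethyl-2a,7b-dihydro-2H-oxeto[3,2-b][1]benzofuran-6-yl]ethenyl}oxy)dimethylsilane F2. Open the oxetane with Et2Al(TMP) as in step 5 to give rac-(2R,3R)-5-{1-[(tert-butyldimethylsilyl)oxy]ethenyl}-6-methoxy-2-(prop-1-en-2-yl)-2,3-dihydro-1-benzofuran-3-ol F3, and release the ketone with Bu4NF buffered with acetic acid, coming back at 8.

Step 6.
- What may go wrong: poor discrimination, because both flanks of the carbinol are bulky; slow acylation, because the cis isopropenyl group shields the hydroxyl; or the reverse preference, in which case the ester fraction carries the wanted enantiomer and a methanolysis is added.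
- Fallback: set out from 8 and esterify with (S)-2-methoxy-2-phenylacetic acid (Steglich conditions). Separate the diastereomers (2R,3R)-5-acetyl-6-methoxy-2-(prop-1-en-2-yl)-2,3-dihydro-1-benzofuran-3-yl (2S)-2-methoxy-2-phenylacetate F4 and (2S,3S)-5-acetyl-6-methoxy-2-(prop-1-en-2-yl)-2,3-dihydro-1-benzofuran-3-yl (2S)-2-methoxy-2-phenylacetate F5 by chromatography or crystallisation, and cleave F4 with K2CO3 in MeOH, coming back at 9. The ester also allows the configuration to be assigned.

Step 11.
- What may go wrong: elimination of the activated C3 oxygen with the C2 hydrogen to the aromatic benzofuran; partial ionisation at C3 (which should still favour the trans ester but would erode stereospecificity); and consumption of 16 by conjugate or SN2′ addition of phosphine or hydrazide.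
- Fallback: set out from 9 and separate inversion from acylation. Mitsunobu reaction with the more acidic 4-nitrobenzoic acid gives (2R,3S)-5-acetyl-6-methoxy-2-(prop-1-en-2-yl)-2,3-dihydro-1-benzofuran-3-yl 4-nitrobenzoate F6. Methanolysis (K2CO3, MeOH) gives the trans alcohol 1-[(2R,3S)-3-hydroxy-6-methoxy-2-(prop-1-en-2-yl)-2,3-dihydro-1-benzofuran-5-yl]ethanone F7 (the same structure as A5). Yamaguchi esterification with 16 (2,4,6-trichlorobenzoyl chloride, Et3N, then F7 and 4-(dimethylamino)pyridine, toluene), the usual way to acylate with angelate-type acids without isomerisation, comes back at 17.

## Further compounds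

F1 | step 4 | rac-1-[(2R,3S)-3-hydroxy-6-methoxy-2-(prop-1-en-2-yl)-2,3-dihydro-1-benzofuran-5-yl]ethanone (racemic trans epimer of 8) | C=C(C)[C@H]1Oc2cc(OC)c(C(C)=O)cc2[C@@H]1O
F0 | step 3 | none | none
F2 | step 5 | rac-tert-butyl({1-[(2aS,7bR)-5-methoxy-2,2-dimethyl-2a,7b-dihydro-2H-oxeto[3,2-b][1]benzofuran-6-yl]ethenyl}oxy)dimethylsilane | C=C(O[Si](C)(C)C(C)(C)C)c1cc2c(cc1OC)O[C@H]3[C@@H]2OC3(C)C
F3 | step 5 | rac-(2R,3R)-5-{1-[(tert-butyldimethylsilyl)oxy]ethenyl}-6-methoxy-2-(prop-1-en-2-yl)-2,3-dihydro-1-benzofuran-3-ol | C=C(C)[C@H]1Oc2cc(OC)c(C(=C)O[Si](C)(C)C(C)(C)C)cc2[C@H]1O
F4 | step 6 | (2R,3R)-5-acetyl-6-methoxy-2-(prop-1-en-2-yl)-2,3-dihydro-1-benzofuran-3-yl (2S)-2-methoxy-2-phenylacetate | C=C(C)[C@H]1Oc2cc(OC)c(C(C)=O)cc2[C@H]1OC(=O)[C@@H](OC)c1ccccc1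
F5 | step 6 | (2S,3S)-5-acetyl-6-methoxy-2-(prop-1-en-2-yl)-2,3-dihydro-1-benzofuran-3-yl (2S)-2-methoxy-2-phenylacetate | C=C(C)[C@@H]1Oc2cc(OC)c(C(C)=O)cc2[C@@H]1OC(=O)[C@@H](OC)c1ccccc1
F6 | step 11 | (2R,3S)-5-acetyl-6-methoxy-2-(prop-1-en-2-yl)-2,3-dihydro-1-benzofuran-3-yl 4-nitrobenzoate | C=C(C)[C@H]1Oc2cc(OC)c(C(C)=O)cc2[C@@H]1OC(=O)c1ccc(cc1)[N+](=O)[O-]
F7 | step 11 | 1-[(2R,3S)-3-hydroxy-6-methoxy-2-(prop-1-en-2-yl)-2,3-dihydro-1-benzofuran-5-yl]ethanone | C=C(C)[C@H]1Oc2cc(OC)c(C(C)=O)cc2[C@@H]1O
A1 | alternative 1 | 1-(7-methoxy-2,2-dimethyl-2H-chromen-6-yl)ethanone | CC(=O)c1cc2C=CC(C)(C)Oc2cc1OC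
A2 | alternative 1 | 1-[(3R,4S)-4-[(tert-butyldimethylsilyl)oxy]-3-hydroxy-7-methoxy-2,2-dimethyl-3,4-dihydro-2H-chromen-6-yl]ethanone | CC(=O)c1cc2c(cc1OC)OC(C)(C)[C@H](O)[C@H]2O[Si](C)(C)C(C)(C)C
A3 | alternative 1 | 1-[(2R,3S)-3-[(tert-butyldimethylsilyl)oxy]-6-methoxy-2-(prop-1-en-2-yl)-2,3-dihydro-1-benzofuran-5-yl]ethanone | C=C(C)[C@H]1Oc2cc(OC)c(C(C)=O)cc2[C@@H]1O[Si](C)(C)C(C)(C)C
A4 | alternative 2 | (2R,5R)-2,5-dimethyl-1-(2-methylprop-2-en-1-yl)thiolan-1-ium tetrafluoroborate | C[C@@H]1CC[C@@H](C)[S+]1CC(C)=C.F[B-](F)(F)F
A5 | alternative 2 | 1-[(2R,3S)-3-hydroxy-6-methoxy-2-(prop-1-en-2-yl)-2,3-dihydro-1-benzofuran-5-yl]ethanone | C=C(C)[C@H]1Oc2cc(OC)c(C(C)=O)cc2[C@@H]1O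
A6 | alternative 3 | 1-(4-hydroxy-5-iodo-2-methoxyphenyl)ethanone | CC(=O)c1cc(I)c(O)cc1OC
A7 | alternative 3 | (1E)-3-methylbuta-1,3-dien-1-yl acetate | CC(=O)O/C=C/C(C)=C
A8 | alternative 3 | (2R,3S)-5-acetyl-6-methoxy-2-(prop-1-en-2-yl)-2,3-dihydro-1-benzofuran-3-yl acetate | C=C(C)[C@H]1Oc2cc(OC)c(C(C)=O)cc2[C@@H]1OC(C)=O
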